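The cis-2-aryl-3-hydroxymethyl dihydrofuran ring (O1–C2–C3–C3a–C7a) is treated as the syn-hydrogenation product of a flat benzofuran, which is cut at O1–C2 and C3a–C3. The key step, a palladium-catalysed heteroannulation, joins the phenol oxygen and the ortho, iodine-bearing carbon of the dihydroconiferyl ring to the two alkyne carbons of an arylpropargyl alcohol that already carries the complete erythro arylglycerol β-aryl ether, so both ring bonds form in one operation and the synthesis converges. The side-chain centres come from an auxiliary-controlled anti-aldol reaction, the ring centres from a catalyst-controlled asymmetric hydrogenation.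

Key step: step 6

Remark on the stereochemistry: in the target the aryl group at C2 and the hydroxymethyl group at C3 of the dihydrobenzofuran are cis (2R,3R), and the side chain is the erythro (1R,2S) arylglycerol ether; the route is built for this isomer.
The enantiomer of the carbene ligand used in step 7 is the one that directs H2 to the face of C2=C3 that gives (2R,3R).

Step 1
Reactants: 1 4-bromo-2,6-dimethoxyphenol; 2 (S)-4-benzyl-3-(chloroacetyl)oxazolidin-2-one
Product: 3 (S)-4-benzyl-3-[(4-bromo-2,6-dimethoxyphenoxy)acetyl]oxazolidin-2-one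
Conditions: K2CO3, NaI (cat.), acetone, 50 °C
Reagents that add atoms: none
Why: Williamson ether synthesis by SN2 attack of the phenoxide on the activated primary α-halo imide (iodide-assisted); the auxiliary centre is not touched.

Step 2
Reactants: 3 (S)-4-benzyl-3-[(4-bromo-2,6-dimethoxyphenoxy)acetyl]oxazolidin-2-one; 4 4-(benzyloxy)-3-methoxybenzaldehyde
Product: 6 (S)-4-benzyl-3-[(2R,3R)-3-(4-benzyloxy-3-methoxyphenyl)-2-(4-bromo-2,6-dimethoxyphenoxy)-3-hydroxypropanoyl]oxazolidin-2-one, via O-trimethylsilyl aldol adduct 5 (not isolated)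
Conditions: MgCl2 (0.2 equiv), Et3N (2.5 equiv), TMSCl (2 equiv), EtOAc, 23 °C; then TFA (cat.), MeOH
Reagents that add atoms: chlorotrimethylsilane, C[Si](C)(C)Cl (its silyl group is kept in 5 only and is lost on work-up)
Why: Magnesium-halide-catalysed anti-selective aldol reaction of a chiral N-acyloxazolidinone (Evans anti-aldol), in which the chelated (Z)-magnesium enolate should react through a boat-like transition state on the face away from the benzyl group (C2 becomes R), the anti topology sets C3 as R, and silylation to 5 releases the metal before acidic methanol frees the alcohol.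

Step 3
Reactants: 6 (S)-4-benzyl-3-[(2R,3R)-3-(4-benzyloxy-3-methoxyphenyl)-2-(4-bromo-2,6-dimethoxyphenoxy)-3-hydroxypropanoyl]oxazolidin-2-one
Product: 7 (1R,2S)-1-(4-benzyloxy-3-methoxyphenyl)-2-(4-bromo-2,6-dimethoxyphenoxy)propane-1,3-diol
Conditions: LiBH4, THF, H2O (1 equiv), 0 °C
Reagents that add atoms: none
Why: Reductive cleavage of the imide by borohydride is the standard auxiliary removal; it should give the primary alcohol without touching the aryl bromide, the benzyl ether or either stereocentre.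

Step 4
Reactants: 7 (1R,2S)-1-(4-benzyloxy-3-methoxyphenyl)-2-(4-bromo-2,6-dimethoxyphenoxy)propane-1,3-diol; 8 prop-2-yn-1-ol
Product: 9 (1R,2S)-1-(4-benzyloxy-3-methoxyphenyl)-2-[4-(3-hydroxyprop-1-ynyl)-2,6-dimethoxyphenoxy]propane-1,3-diol
Conditions: PdCl2(PhCN)2 (3 mol%), P(t-Bu)3 (6 mol%), CuI (2 mol%), i-Pr2NH, dioxane, rt
Reagents that add atoms: none
Why: Sonogashira coupling; the bulky electron-rich phosphine should allow oxidative addition to the electron-rich aryl bromide at room temperature, and free hydroxyls are tolerated.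

Step 5
Reactants: 10 4-(3-hydroxypropyl)-2-methoxyphenol (dihydroconiferyl alcohol)
Product: 11 4-(3-hydroxypropyl)-2-iodo-6-methoxyphenol
Conditions: NIS, TsOH (cat.), MeCN, 0 °C to rt
Reagents that add atoms: N-iodosuccinimide, O=C1CCC(=O)N1I
Why: Electrophilic aromatic iodination directed ortho to the phenol hydroxyl, the para position being blocked by the side chain.

Step 6
Reactants: 9 (1R,2S)-1-(4-benzyloxy-3-methoxyphenyl)-2-[4-(3-hydroxyprop-1-ynyl)-2,6-dimethoxyphenoxy]propane-1,3-diol; 11 4-(3-hydroxypropyl)-2-iodo-6-methoxyphenol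
Product: 12 (1R,2S)-1-(4-benzyloxy-3-methoxyphenyl)-2-{4-[3-(hydroxymethyl)-5-(3-hydroxypropyl)-7-methoxybenzofuran-2-yl]-2,6-dimethoxyphenoxy}propane-1,3-diol
Conditions: Pd(OAc)2 (5 mol%), LiCl (1 equiv), Na2CO3 (3 equiv), DMF, 100 °C
Reagents that add atoms: none
Why: Larock heteroannulation: the C–I bond of 11 adds oxidatively to zerovalent palladium, the alkyne of 9 undergoes syn-carbopalladation (forming C3a–C3), the phenoxide displaces iodide on palladium, and C–O reductive elimination from the six-membered oxapalladacycle forms O1–C2. The closest known reaction type is the palladium-catalysed annulation of internal alkynes by o-iodophenols to 2,3-disubstituted benzofurans. The furan ring is closed by reductive elimination at the metal, so the operation is a formal (3+2) heteroannulation and not a nucleophilic ring closure. No stereocentre is formed; the step lays down the planar C2=C3 bond from which step 7 sets both ring centres. The selectivity needed is regiochemical (aryl at C2, CH2OH at C3), and it should be secured because the larger, conjugating aryl substituent of the alkyne ends up on the carbon bound to palladium, which is the carbon that then bonds to oxygen. The four free hydroxyls, the benzyl ether and the side-chain centres should be inert to the carbonate base because no free para-phenol is present to open a quinone methide pathway.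

Step 7
Reactants: 12 (1R,2S)-1-(4-benzyloxy-3-methoxyphenyl)-2-{4-[3-(hydroxymethyl)-5-(3-hydroxypropyl)-7-methoxybenzofuran-2-yl]-2,6-dimethoxyphenoxy}propane-1,3-diol
Product: 13 (1R,2S)-1-(4-benzyloxy-3-methoxyphenyl)-2-{4-[(2R,3R)-3-(hydroxymethyl)-5-(3-hydroxypropyl)-7-methoxy-2,3-dihydrobenzofuran-2-yl]-2,6-dimethoxyphenoxy}propane-1,3-diol
Conditions: H2 (80 bar), Ru(cod)(2-methylallyl)2 (5 mol%), C2-symmetric 1,3-bis[1-(naphthalen-1-yl)ethyl]-4,5-dihydroimidazolium tetrafluoroborate (10 mol%, whichever enantiomer leads to the 2R,3R ring), KOt-Bu (15 mol%), toluene–t-AmOH, 40 °C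
Reagents that add atoms: none
Why: Asymmetric hydrogenation of the furan ring of a benzofuran with a chiral ruthenium N-heterocyclic carbene catalyst; syn delivery of H2 to one face of C2=C3 sets C2 and C3 together as cis, and the face is chosen by the catalyst, independent of the remote side-chain centres.

Step 8
Reactants: 13 (1R,2S)-1-(4-benzyloxy-3-methoxyphenyl)-2-{4-[(2R,3R)-3-(hydroxymethyl)-5-(3-hydroxypropyl)-7-methoxy-2,3-dihydrobenzofuran-2-yl]-2,6-dimethoxyphenoxy}propane-1,3-diol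
Product: 14 (1R,2S)-1-(4-hydroxy-3-methoxyphenyl)-2-{4-[(2R,3R)-3-(hydroxymethyl)-5-(3-hydroxypropyl)-7-methoxy-2,3-dihydrobenzofuran-2-yl]-2,6-dimethoxyphenoxy}propane-1,3-diol (target)
Conditions: H2 (1 atm), 10% palladium on carbon, EtOAc–MeOH, rt, stopped at full conversion
Reagents that add atoms: none
Why: Hydrogenolysis of the primary benzyl aryl ether; in neutral solvent at 1 atm the hindered secondary C2–O1 ether and the benzylic side-chain hydroxyl should survive.

Compound list
1 | 4-bromo-2,6-dimethoxyphenol | COc1cc(Br)cc(OC)c1O | starting material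
2 | (S)-4-benzyl-3-(chloroacetyl)oxazolidin-2-one | O=C(CCl)N1C(=O)OC[C@@H]1Cc1ccccc1 | starting material
3 | (S)-4-benzyl-3-[(4-bromo-2,6-dimethoxyphenoxy)acetyl]oxazolidin-2-one | COc1cc(Br)cc(OC)c1OCC(=O)N1C(=O)OC[C@@H]1Cc1ccccc1 | intermediate
4 | 4-(benzyloxy)-3-methoxybenzaldehyde | COc1cc(C=O)ccc1OCc1ccccc1 | starting material
5 | O-trimethylsilyl ether of aldol adduct 6 | COc1cc([C@@H](O[Si](C)(C)C)[C@H](C(=O)N2C(=O)OC[C@@H]2Cc2ccccc2)Oc2c(OC)cc(Br)cc2OC)ccc1OCc1ccccc1 | intermediate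
6 | (S)-4-benzyl-3-[(2R,3R)-3-(4-benzyloxy-3-methoxyphenyl)-2-(4-bromo-2,6-dimethoxyphenoxy)-3-hydroxypropanoyl]oxazolidin-2-one | COc1cc([C@@H](O)[C@H](C(=O)N2C(=O)OC[C@@H]2Cc2ccccc2)Oc2c(OC)cc(Br)cc2OC)ccc1OCc1ccccc1 | intermediate
7 | (1R,2S)-1-(4-benzyloxy-3-methoxyphenyl)-2-(4-bromo-2,6-dimethoxyphenoxy)propane-1,3-diol | COc1cc([C@@H](O)[C@H](CO)Oc2c(OC)cc(Br)cc2OC)ccc1OCc1ccccc1 | intermediate
8 | prop-2-yn-1-ol | C#CCO | starting material
9 | (1R,2S)-1-(4-benzyloxy-3-methoxyphenyl)-2-[4-(3-hydroxyprop-1-ynyl)-2,6-dimethoxyphenoxy]propane-1,3-diol | COc1cc([C@@H](O)[C@H](CO)Oc2c(OC)cc(C#CCO)cc2OC)ccc1OCc1ccccc1 | intermediate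
10 | 4-(3-hydroxypropyl)-2-methoxyphenol | COc1cc(CCCO)ccc1O | starting material
11 | 4-(3-hydroxypropyl)-2-iodo-6-methoxyphenol | COc1cc(CCCO)cc(I)c1O | intermediate
12 | (1R,2S)-1-(4-benzyloxy-3-methoxyphenyl)-2-{4-[3-(hydroxymethyl)-5-(3-hydroxypropyl)-7-methoxybenzofuran-2-yl]-2,6-dimethoxyphenoxy}propane-1,3-diol | COc1cc([C@@H](O)[C@H](CO)Oc2c(OC)cc(-c3oc4c(OC)cc(CCCO)cc4c3CO)cc2OC)ccc1OCc1ccccc1 | intermediate
13 | (1R,2S)-1-(4-benzyloxy-3-methoxyphenyl)-2-{4-[(2R,3R)-3-(hydroxymethyl)-5-(3-hydroxypropyl)-7-methoxy-2,3-dihydrobenzofuran-2-yl]-2,6-dimethoxyphenoxy}propane-1,3-diol | COc1cc([C@@H](O)[C@H](CO)Oc2c(OC)cc([C@@H]3Oc4c(OC)cc(CCCO)cc4[C@@H]3CO)cc2OC)ccc1OCc1ccccc1 | intermediate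
14 | (1R,2S)-1-(4-hydroxy-3-methoxyphenyl)-2-{4-[(2R,3R)-3-(hydroxymethyl)-5-(3-hydroxypropyl)-7-methoxy-2,3-dihydrobenzofuran-2-yl]-2,6-dimethoxyphenoxy}propane-1,3-diol | COc1cc([C@@H](O)[C@H](CO)Oc2c(OC)cc([C@@H]3Oc4c(OC)cc(CCCO)cc4[C@@H]3CO)cc2OC)ccc1O | target

Total step count: 8. Longest linear sequence: 7 steps (1, 2, 3, 4, 6, 7, 8); step 5 is a one-step branch.

Steps most likely to fail

Step 7. The tetrasubstituted C2=C3 bond may not turn over, or the catalyst may lose facial control, because the four free hydroxyls can bind ruthenium and the substrate is far more polar than typical benzofuran substrates. The fallback sets out from 12 and comes back at 14, replacing steps 7 and 8. Heterogeneous syn-hydrogenation over 10% palladium on carbon (H2, 5 bar, EtOAc–MeOH) should reduce the furan ring cis from either face and remove the benzyl group in the same operation. This gives 14 together with (1R,2S)-1-(4-hydroxy-3-methoxyphenyl)-2-{4-[(2S,3S)-3-(hydroxymethyl)-5-(3-hydroxypropyl)-7-methoxy-2,3-dihydrobenzofuran-2-yl]-2,6-dimethoxyphenoxy}propane-1,3-diol F1. Because the side-chain centres are fixed, 14 and F1 are diastereomers and are separated by preparative HPLC.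

Step 6. Alkyne insertion may leak to the 3-aryl-2-hydroxymethyl regioisomer, or the unhindered alkyne may insert twice before the slow C–O reductive elimination. The fallback sets out from 7 and 11 and comes back at 12, fixing the regiochemistry by construction. Sonogashira coupling of 7 with ethynyltrimethylsilane should give (1R,2S)-1-(4-benzyloxy-3-methoxyphenyl)-2-{2,6-dimethoxy-4-[(trimethylsilyl)ethynyl]phenoxy}propane-1,3-diol F2, and K2CO3 in MeOH the terminal alkyne (1R,2S)-1-(4-benzyloxy-3-methoxyphenyl)-2-(4-ethynyl-2,6-dimethoxyphenoxy)propane-1,3-diol F3. A copper-cocatalysed Sonogashira coupling of F3 with 11 at room temperature (PdCl2(PPh3)2, CuI, Et3N) should give the o-alkynylphenol (1R,2S)-1-(4-benzyloxy-3-methoxyphenyl)-2-(4-{[2-hydroxy-5-(3-hydroxypropyl)-3-methoxyphenyl]ethynyl}-2,6-dimethoxyphenoxy)propane-1,3-diol F4. Oxidative cyclisation with methoxycarbonylation (PdI2, thiourea, CBr4, Cs2CO3, CO, MeOH) should then give methyl 2-(4-{[(1R,2S)-1-(4-benzyloxy-3-methoxyphenyl)-1,3-dihydroxypropan-2-yl]oxy}-3,5-dimethoxyphenyl)-5-(3-hydroxypropyl)-7-methoxybenzofuran-3-carboxylate F5, and DIBAL-H reduction of the ester gives 12.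

Step 2. The anti-selectivity may erode because the α-aryloxy oxygen competes for magnesium, and the electron-rich aldehyde may add slowly and reversibly. The fallback sets out from 1 and 4 and comes back at 7. Alkylation of 1 with (R)-4-benzyl-3-(chloroacetyl)oxazolidin-2-one should give (R)-4-benzyl-3-[(4-bromo-2,6-dimethoxyphenoxy)acetyl]oxazolidin-2-one F6. Its boron enolate (Bu2BOTf, i-Pr2NEt, CH2Cl2, −78 °C) should add to 4 in the syn sense to give (R)-4-benzyl-3-[(2R,3S)-3-(4-benzyloxy-3-methoxyphenyl)-2-(4-bromo-2,6-dimethoxyphenoxy)-3-hydroxypropanoyl]oxazolidin-2-one F7. Mitsunobu inversion of the carbinol centre (4-nitrobenzoic acid, PPh3, DIAD) should give the (2R,3R) 4-nitrobenzoate (R)-4-benzyl-3-[(2R,3R)-3-(4-benzyloxy-3-methoxyphenyl)-2-(4-bromo-2,6-dimethoxyphenoxy)-3-(4-nitrobenzoyloxy)propanoyl]oxazolidin-2-one F8. LiBH4 then cleaves both the ester and the imide to give 7.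

Further compounds
F1 | step 7 | (1R,2S)-1-(4-hydroxy-3-methoxyphenyl)-2-{4-[(2S,3S)-3-(hydroxymethyl)-5-(3-hydroxypropyl)-7-methoxy-2,3-dihydrobenzofuran-2-yl]-2,6-dimethoxyphenoxy}propane-1,3-diol | COc1cc([C@@H](O)[C@H](CO)Oc2c(OC)cc([C@H]3Oc4c(OC)cc(CCCO)cc4[C@H]3CO)cc2OC)ccc1O
F2 | step 6 | (1R,2S)-1-(4-benzyloxy-3-methoxyphenyl)-2-{2,6-dimethoxy-4-[(trimethylsilyl)ethynyl]phenoxy}propane-1,3-diol | COc1cc([C@@H](O)[C@H](CO)Oc2c(OC)cc(C#C[Si](C)(C)C)cc2OC)ccc1OCc1ccccc1
F3 | step 6 | (1R,2S)-1-(4-benzyloxy-3-methoxyphenyl)-2-(4-ethynyl-2,6-dimethoxyphenoxy)propane-1,3-diol | COc1cc([C@@H](O)[C@H](CO)Oc2c(OC)cc(C#C)cc2OC)ccc1OCc1ccccc1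
F4 | step 6 | (1R,2S)-1-(4-benzyloxy-3-methoxyphenyl)-2-(4-{[2-hydroxy-5-(3-hydroxypropyl)-3-methoxyphenyl]ethynyl}-2,6-dimethoxyphenoxy)propane-1,3-diol | COc1cc([C@@H](O)[C@H](CO)Oc2c(OC)cc(C#Cc3cc(CCCO)cc(OC)c3O)cc2OC)ccc1OCc1ccccc1
F5 | step 6 | methyl 2-(4-{[(1R,2S)-1-(4-benzyloxy-3-methoxyphenyl)-1,3-dihydroxypropan-2-yl]oxy}-3,5-dimethoxyphenyl)-5-(3-hydroxypropyl)-7-methoxybenzofuran-3-carboxylate | COc1cc([C@@H](O)[C@H](CO)Oc2c(OC)cc(-c3oc4c(OC)cc(CCCO)cc4c3C(=O)OC)cc2OC)ccc1OCc1ccccc1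
F6 | step 2 | (R)-4-benzyl-3-[(4-bromo-2,6-dimethoxyphenoxy)acetyl]oxazolidin-2-one | COc1cc(Br)cc(OC)c1OCC(=O)N1C(=O)OC[C@H]1Cc1ccccc1
F7 | step 2 | (R)-4-benzyl-3-[(2R,3S)-3-(4-benzyloxy-3-methoxyphenyl)-2-(4-bromo-2,6-dimethoxyphenoxy)-3-hydroxypropanoyl]oxazolidin-2-one | COc1cc([C@H](O)[C@H](C(=O)N2C(=O)OC[C@H]2Cc2ccccc2)Oc2c(OC)cc(Br)cc2OC)ccc1OCc1ccccc1
F8 | step 2 | (R)-4-benzyl-3-[(2R,3R)-3-(4-benzyloxy-3-methoxyphenyl)-2-(4-bromo-2,6-dimethoxyphenoxy)-3-(4-nitrobenzoyloxy)propanoyl]oxazolidin-2-one | COc1cc([C@@H](OC(=O)c2ccc(cc2)[N+](=O)[O-])[C@H](C(=O)N2C(=O)OC[C@H]2Cc2ccccc2)Oc2c(OC)cc(Br)cc2OC)ccc1OCc1ccccc1
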